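## The problem

- The target is the p-coumarate ester of a 2-aryl-3-(hydroxymethyl)-2,3-dihydrobenzofuran neolignan. Ring O1–C2–C3–C3a–C7a is fused to a 1,2,3,5-tetrasubstituted arene carrying 7-OMe and a 5-(3-hydroxypropyl) chain.
- C2 (R) and C3 (S) are contiguous and trans, and must be set in absolute terms. Nothing else in the molecule can control them.
- C2 is a benzylic ether carbon on an electron-rich 4-hydroxyaryl ring. Its C2–O1 bond can ionise in acid, or open from the phenoxide (para-quinone methide), and either path epimerises C2.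
- C3 is configurationally labile only while it carries a carbonyl group. In that state it can also open the ring by E1cB loss of O1.
- There are two primary alcohols of similar reactivity and only C3–CH2OH is acylated, so the two must never be free together.
- The (E)-cinnamate ester excludes hydrogenation, hydride and hydroxide once it is in place, and the two free phenols exclude oxidants at the end.
- The enabling feature: C3 bears an exocyclic oxygenated one-carbon unit and is bonded directly to arene carbon C3a, while C2 bears the aryl group and O1. The array C3a–C3(–C)–C2(Ar)–O1 is the 1,2-aryl-shift isomer of the array C4a–C4(=O)–C3–C2(Ar)–O1 of a flavanone (ring O1–C2–C3–C4–C4a–C8a). The five-membered ring can therefore come from a chroman-4-one that expels C4 as the exocyclic carbon.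
- This reduces the two-centre problem to one stereocentre on a six-membered enone, where catalytic asymmetric conjugate addition is well established; C3 then follows by relay.

## Retrosynthesis

**Ester and silyl groups.** Target 23 is traced to its tris-silyl ether 22 by cleaving three O–Si bonds, and 22 to alcohol 18 and acid 21 by cutting the C3–CH2O–C(=O) ester bond. Acylating late, on a substrate whose only free hydroxyl is C3–CH2OH, removes the regiochemical problem. Silicon on every other oxygen leaves buffered fluoride as the only operation after the cinnamate is installed. Acid 21 comes from p-coumaric acid 19 through silyl ester 20.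

**Side chain.** Alcohol 18 is cut at the C5–CH2 (sp2–sp3) bond to aryl bromide 15 and alkylborane 17, made in the flask from allyl silyl ether 16. The chain thus arrives with its own protecting group. The bromine that stands in for it is inert to the Pd(II), iodine(III) and hydride steps before it, where a silyl ether or free alcohol would not be.

**Oxidation level at C3.** Alcohol 15 comes from methyl ester 14 by reduction. Doing this directly after the ring contraction removes the acidifying carbonyl from C3 before any basic step.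

**Key disconnection.** Ester 14 is traced to flavanone 10 by breaking C3–C3a and re-forming C4–C4a, with the ester carbon returning to the ring as the C4 ketone. Forward, this is an oxidative ring contraction through enol ether 11, iodane 12 and orthoester 13. Against cuts that build the five-membered ring directly, this one asks for only one stereocentre in the precursor and gives the trans relationship by mechanism. The forward step must transfer C2 unchanged and make the ring bond migrate, not the B-ring.

**Flavanone.** Flavanone 10 is cut at the C2–aryl bond to chromone 4 and boronic acid 9. This is the most convergent cut and sets C2 by asymmetric conjugate addition. The reaction must tolerate the aryl bromide and the silyl ether.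

**Building blocks.** Chromone 4 comes from bromo ketone 2 through enaminone 3, and 2 from commercial ketone 1. Boronic acid 9 comes from silyl ether 6 through aryllithium 7 and borate 8, and 6 from commercial bromophenol 5.

## Roads not taken

**Alternative 1:** The most obvious plan cuts C3–C3a and C2–O1 together. Oxidative radical dimerisation of methyl ferulate (Ag2O) gives racemic trans-dehydrodiferulate A1 in one step. The chosen plan is better for three reasons. The coupling has no absolute stereocontrol, so a resolution discards half the material. β–O–4 and β–β coupling modes compete. Both side chains emerge at the same oxidation level, so telling the C3 carbon from the chain terminus, and saturating the chain alkene, would cost more steps than the dimerisation saves.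

**Alternative 2:** Cut C2–C3. Aryl diazoacetate A2 would undergo intramolecular Rh(II)-carbenoid insertion into the benzylic C–H bond of its ortho benzyl ether under a chiral Rh(II) carboxylate. The insertion is inherently cis-selective, so a base-mediated C3 epimerisation of a β-aryloxy ester would be needed, which risks E1cB ring opening. A2 also needs a longer run-up (arylacetate on a tetrasubstituted arene, O-benzylation, diazo transfer) than flavanone 10. The catalyst would have to control two centres, where the chosen plan controls one and relays the second.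

**Alternative 3:** Cut O1–C7a. Racemic keto ester A3, whose α-centre is labile, would undergo Ru-catalysed asymmetric transfer hydrogenation with dynamic kinetic resolution to hydroxy ester A4. Intramolecular Cu-catalysed O-arylation onto the ortho iodide would then close the ring. This needs an arene with two differentiated halogens. It also requires C–O coupling of a β-hydroxy ester under base, where retro-aldol cleavage and dehydration compete, on an electron-rich, flanked aryl iodide. Three operations would do what the ring contraction does in one.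

Key step: step 6

Assumption: the target is read as the (2R,3S), 2,3-trans isomer. The sense of induction of Pd/(S)-t-BuPyOx on chromone 4 is taken to follow that known for cyclic enones, which would give (2R)-10; if it proves opposite, (R)-t-BuPyOx is used with no other change.

## Route

Step 1
Reactants: 1 1-(2-hydroxy-3-methoxyphenyl)ethan-1-one
Product: 2 1-(5-bromo-2-hydroxy-3-methoxyphenyl)ethan-1-one
Conditions: NBS (1.05 equiv), MeCN, 0 °C to rt
Reagents that add atoms: N-bromosuccinimide, O=C1CCC(=O)N1Br
Why: Electrophilic aromatic bromination; the phenol directs to its para position C5 (both ortho positions are occupied) and the acetyl group is meta-directing to the same carbon.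

Step 2
Reactants: 2 1-(5-bromo-2-hydroxy-3-methoxyphenyl)ethan-1-one
Product: 4 6-bromo-8-methoxy-4H-chromen-4-one, via enaminone 3 (not isolated)
Conditions: Me2NCH(OMe)2, toluene, 100 °C; then conc. HCl, CH2Cl2, rt
Reagents that add atoms: N,N-dimethylformamide dimethyl acetal, COC(OC)N(C)C
Why: Standard chromone synthesis: condensation at the methyl ketone gives the enaminone, and acid then promotes oxa-Michael addition of the phenol and loss of dimethylamine.

Step 3
Reactants: 5 4-bromo-2-methoxyphenol
Product: 6 (4-bromo-2-methoxyphenoxy)tri(propan-2-yl)silane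
Conditions: TIPSCl, imidazole, DMF, rt
Reagents that add atoms: triisopropylsilyl chloride, CC(C)[Si](Cl)(C(C)C)C(C)C
Why: Phenol silylation; the aryl triisopropylsilyl ether is chosen because it should survive aryllithium formation, aqueous Pd catalysis, acidic orthoformate, hydride and phosphate base, and leaves with fluoride at the end.

Step 4
Reactants: 6 (4-bromo-2-methoxyphenoxy)tri(propan-2-yl)silane
Product: 9 [3-methoxy-4-(triisopropylsilyloxy)phenyl]boronic acid, via aryllithium 7 (not isolated), via lithium arylborate 8 (not isolated)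
Conditions: n-BuLi, THF, −78 °C; B(OiPr)3, −78 °C to rt; 1 M HCl
Reagents that add atoms: triisopropyl borate, CC(C)OB(OC(C)C)OC(C)C; water, O
Why: Bromine–lithium exchange is faster than any ortho-lithiation at −78 °C; the aryllithium is trapped by the borate and the ate complex is hydrolysed to the boronic acid.

Step 5
Reactants: 4 6-bromo-8-methoxy-4H-chromen-4-one; 9 [3-methoxy-4-(triisopropylsilyloxy)phenyl]boronic acid
Product: 10 (2R)-6-bromo-8-methoxy-2-[3-methoxy-4-(triisopropylsilyloxy)phenyl]-2,3-dihydro-4H-chromen-4-one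
Conditions: 9 (2 equiv), Pd(OCOCF3)2 (5 mol%), (S)-t-BuPyOx (6 mol%), NH4PF6 (30 mol%), H2O (5 equiv), ClCH2CH2Cl, 60 °C
Reagents that add atoms: none
Why: Pd(II)-catalysed asymmetric conjugate addition of an arylboronic acid to a chromone (transmetalation, enone insertion, protonolysis of the Pd enolate); the pyridine–oxazoline ligand differentiates the enone faces and sets C2 as R. Palladium stays in the +2 state, so the aryl bromide should not be touched.

Step 6
Reactants: 10 (2R)-6-bromo-8-methoxy-2-[3-methoxy-4-(triisopropylsilyloxy)phenyl]-2,3-dihydro-4H-chromen-4-one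
Product: 14 methyl (2R,3R)-5-bromo-7-methoxy-2-[3-methoxy-4-(triisopropylsilyloxy)phenyl]-2,3-dihydro-1-benzofuran-3-carboxylate, via enol ether 11 (not isolated), via ketal iodane 12 (not isolated), via orthoester 13 (not isolated)
Conditions: PhI(OAc)2 (1.3 equiv), conc. H2SO4 (0.5 equiv), HC(OMe)3, 0 °C to rt; aq. NaHCO3 work-up
Reagents that add atoms: trimethyl orthoformate, COC(OC)OC; water, O
Why: Acid and trimethyl orthoformate convert the C4 ketone into enol ether 11, which (diacetoxyiodo)benzene attacks at C3 on the face anti to the C2 aryl group, methanol capturing C4 to give the 2,3-trans ketal iodane 12. In the half-chair of 12 the C2 aryl and C3 iodanyl groups are both equatorial, so the C3–I bond is antiperiplanar to the ring bond C4–C4a and not to the C2–aryl bond; loss of iodobenzene is therefore assisted by a 1,2-shift of arene carbon C4a from C4 to C3 through a bridged phenonium-type transition state, and the resulting dimethoxycarbenium ion is trapped as orthoester 13 and hydrolysed to ester 14 on work-up. The closest known reaction type is the iodine(III)- or thallium(III)-mediated oxidative 1,2-aryl migration of aryl ketones in orthoformate, which on flavanones is the established ring contraction to trans-2-aryl-2,3-dihydrobenzofuran-3-carboxylates. The five-membered ring O1–C2–C3–C3a–C7a is closed not by a cyclisation but by contraction of the six-membered ring: the C3–C3a bond forms (formally a 3-exo-tet attack of the arene on C3) as the C4–C4a bond breaks, and C4 is expelled as the exocyclic ester carbon. C2 is a spectator whose four bonds are untouched, so the R configuration from step 5 is carried over; C3 is set by substrate control, since anti iodination followed by migration with inversion at C3 places the expelled carbon trans to the aryl group, giving (2R,3R)-14, which is also the thermodynamically preferred diastereomer. The step needs ring-bond migration to win over B-ring migration (isoflavone), elimination (flavone) and ionisation of the benzylic C2–O1 bond; the diequatorial conformer, the ortho-oxygen-activated migrating arene, the ketal-forming medium that suppresses enolisation of the free ketone, and the silyloxy group on the B-ring (a weaker donor than alkoxy) all act in that direction.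

Step 7
Reactants: 14 methyl (2R,3R)-5-bromo-7-methoxy-2-[3-methoxy-4-(triisopropylsilyloxy)phenyl]-2,3-dihydro-1-benzofuran-3-carboxylate
Product: 15 [(2R,3S)-5-bromo-7-methoxy-2-[3-methoxy-4-(triisopropylsilyloxy)phenyl]-2,3-dihydro-1-benzofuran-3-yl]methanol
Conditions: LiBH4, THF, MeOH (1 equiv), 0 °C to rt
Reagents that add atoms: none
Why: Chemoselective borohydride reduction of the methyl ester; the reagent is too weakly basic to enolise C3, and the aryl bromide and aryl silyl ether are inert. The descriptor at C3 changes from R to S only because the CIP priorities change.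

Step 8
Reactants: 15 [(2R,3S)-5-bromo-7-methoxy-2-[3-methoxy-4-(triisopropylsilyloxy)phenyl]-2,3-dihydro-1-benzofuran-3-yl]methanol; 16 tert-butyldimethyl(prop-2-en-1-yloxy)silane
Product: 18 [(2R,3S)-5-[3-(tert-butyldimethylsilyloxy)propyl]-7-methoxy-2-[3-methoxy-4-(triisopropylsilyloxy)phenyl]-2,3-dihydro-1-benzofuran-3-yl]methanol, via alkylborane 17 (not isolated)
Conditions: 16 (1.5 equiv), 9-BBN, THF, 0 °C to rt; then 15, Pd(dppf)Cl2 (5 mol%), 3 M aq. K3PO4, DMF, 60 °C
Reagents that add atoms: none
Why: Anti-Markovnikov hydroboration of the terminal alkene gives the B-alkyl-9-BBN, and B-alkyl Suzuki–Miyaura coupling with the aryl bromide forms the C5–CH2 bond. With the ester gone, neither stereocentre is acidic, and aqueous phosphate is mild enough for the aryl silyl ether.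

Step 9
Reactants: 19 (E)-3-(4-hydroxyphenyl)prop-2-enoic acid
Product: 21 (E)-3-[4-(tert-butyldimethylsilyloxy)phenyl]prop-2-enoic acid, via silyl ester 20 (not isolated)
Conditions: TBSCl (2.2 equiv), imidazole, DMF, rt; then AcOH, THF/H2O, rt
Reagents that add atoms: tert-butyldimethylsilyl chloride, CC(C)(C)[Si](C)(C)Cl
Why: Bis-silylation followed by selective hydrolysis of the much more labile silyl ester leaves the aryl silyl ether and frees the acid.

Step 10
Reactants: 18 [(2R,3S)-5-[3-(tert-butyldimethylsilyloxy)propyl]-7-methoxy-2-[3-methoxy-4-(triisopropylsilyloxy)phenyl]-2,3-dihydro-1-benzofuran-3-yl]methanol; 21 (E)-3-[4-(tert-butyldimethylsilyloxy)phenyl]prop-2-enoic acid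
Product: 22 [(2R,3S)-5-[3-(tert-butyldimethylsilyloxy)propyl]-7-methoxy-2-[3-methoxy-4-(triisopropylsilyloxy)phenyl]-2,3-dihydro-1-benzofuran-3-yl]methyl (E)-3-[4-(tert-butyldimethylsilyloxy)phenyl]prop-2-enoate
Conditions: EDC·HCl, DMAP (cat.), CH2Cl2, 0 °C to rt
Reagents that add atoms: none
Why: Steglich esterification; C3–CH2OH is the only free hydroxyl, so no regiochemical question arises, and the conditions do not isomerise the (E)-alkene.

Step 11
Reactants: 22 [(2R,3S)-5-[3-(tert-butyldimethylsilyloxy)propyl]-7-methoxy-2-[3-methoxy-4-(triisopropylsilyloxy)phenyl]-2,3-dihydro-1-benzofuran-3-yl]methyl (E)-3-[4-(tert-butyldimethylsilyloxy)phenyl]prop-2-enoate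
Product: 23 [(2R,3S)-2-(4-hydroxy-3-methoxyphenyl)-5-(3-hydroxypropyl)-7-methoxy-2,3-dihydro-1-benzofuran-3-yl]methyl (E)-3-(4-hydroxyphenyl)prop-2-enoate
Conditions: TBAF/AcOH (1:1, excess), THF, 0 °C to rt
Reagents that add atoms: none
Why: Fluoride cleaves the two aryl silyl ethers and the primary alkyl silyl ether. The acetic acid buffer keeps the liberated phenols protonated, which should prevent phenoxide-driven opening of the C2–O1 bond and cleavage or transfer of the cinnamate.

## Compound list

1 | 1-(2-hydroxy-3-methoxyphenyl)ethan-1-one | CC(=O)c1cccc(OC)c1O | starting material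
2 | 1-(5-bromo-2-hydroxy-3-methoxyphenyl)ethan-1-one | CC(=O)c1cc(Br)cc(OC)c1O | intermediate
3 | (E)-1-(5-bromo-2-hydroxy-3-methoxyphenyl)-3-(dimethylamino)prop-2-en-1-one | CN(C)/C=C/C(=O)c1cc(Br)cc(OC)c1O | intermediate
4 | 6-bromo-8-methoxy-4H-chromen-4-one | O=c1ccoc2c(OC)cc(Br)cc12 | intermediate
5 | 4-bromo-2-methoxyphenol | COc1cc(Br)ccc1O | starting material
6 | (4-bromo-2-methoxyphenoxy)tri(propan-2-yl)silane | COc1cc(Br)ccc1O[Si](C(C)C)(C(C)C)C(C)C | intermediate
7 | [3-methoxy-4-(triisopropylsilyloxy)phenyl]lithium | [Li]c1ccc(O[Si](C(C)C)(C(C)C)C(C)C)c(OC)c1 | intermediate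
8 | lithium [3-methoxy-4-(triisopropylsilyloxy)phenyl]tri(propan-2-yloxy)borate | [Li+].CC(C)O[B-](OC(C)C)(OC(C)C)c1ccc(O[Si](C(C)C)(C(C)C)C(C)C)c(OC)c1 | intermediate
9 | [3-methoxy-4-(triisopropylsilyloxy)phenyl]boronic acid | COc1cc(B(O)O)ccc1O[Si](C(C)C)(C(C)C)C(C)C | intermediate
10 | (2R)-6-bromo-8-methoxy-2-[3-methoxy-4-(triisopropylsilyloxy)phenyl]-2,3-dihydro-4H-chromen-4-one | COc1cc([C@@H]2Oc3c(OC)cc(Br)cc3C(=O)C2)ccc1O[Si](C(C)C)(C(C)C)C(C)C | intermediate
11 | (2R)-6-bromo-4,8-dimethoxy-2-[3-methoxy-4-(triisopropylsilyloxy)phenyl]-2H-chromene | COc1cc([C@@H]2Oc3c(OC)cc(Br)cc3C(OC)=C2)ccc1O[Si](C(C)C)(C(C)C)C(C)C | intermediate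
12 | (2S,3S)-3-[acetoxy(phenyl)-λ3-iodanyl]-6-bromo-4,4,8-trimethoxy-2-[3-methoxy-4-(triisopropylsilyloxy)phenyl]-3,4-dihydro-2H-chromene (2,3-trans; C2 spatially as in 10) | COc1cc([C@@H]2Oc3c(OC)cc(Br)cc3C(OC)(OC)[C@H]2I(OC(C)=O)c2ccccc2)ccc1O[Si](C(C)C)(C(C)C)C(C)C | intermediate
13 | (2R,3R)-5-bromo-7-methoxy-2-[3-methoxy-4-(triisopropylsilyloxy)phenyl]-3-(trimethoxymethyl)-2,3-dihydro-1-benzofuran | COc1cc([C@@H]2Oc3c(OC)cc(Br)cc3[C@H]2C(OC)(OC)OC)ccc1O[Si](C(C)C)(C(C)C)C(C)C | intermediate
14 | methyl (2R,3R)-5-bromo-7-methoxy-2-[3-methoxy-4-(triisopropylsilyloxy)phenyl]-2,3-dihydro-1-benzofuran-3-carboxylate | COc1cc([C@@H]2Oc3c(OC)cc(Br)cc3[C@H]2C(=O)OC)ccc1O[Si](C(C)C)(C(C)C)C(C)C | intermediate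
15 | [(2R,3S)-5-bromo-7-methoxy-2-[3-methoxy-4-(triisopropylsilyloxy)phenyl]-2,3-dihydro-1-benzofuran-3-yl]methanol | COc1cc([C@@H]2Oc3c(OC)cc(Br)cc3[C@H]2CO)ccc1O[Si](C(C)C)(C(C)C)C(C)C | intermediate
16 | tert-butyldimethyl(prop-2-en-1-yloxy)silane | C=CCO[Si](C)(C)C(C)(C)C | starting material
17 | 9-[3-(tert-butyldimethylsilyloxy)propyl]-9-borabicyclo[3.3.1]nonane | CC(C)(C)[Si](C)(C)OCCCB1C2CCCC1CCC2 | intermediate
18 | [(2R,3S)-5-[3-(tert-butyldimethylsilyloxy)propyl]-7-methoxy-2-[3-methoxy-4-(triisopropylsilyloxy)phenyl]-2,3-dihydro-1-benzofuran-3-yl]methanol | COc1cc([C@@H]2Oc3c(OC)cc(CCCO[Si](C)(C)C(C)(C)C)cc3[C@H]2CO)ccc1O[Si](C(C)C)(C(C)C)C(C)C | intermediate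
19 | (E)-3-(4-hydroxyphenyl)prop-2-enoic acid | OC(=O)/C=C/c1ccc(O)cc1 | starting material
20 | tert-butyldimethylsilyl (E)-3-[4-(tert-butyldimethylsilyloxy)phenyl]prop-2-enoate | CC(C)(C)[Si](C)(C)OC(=O)/C=C/c1ccc(O[Si](C)(C)C(C)(C)C)cc1 | intermediate
21 | (E)-3-[4-(tert-butyldimethylsilyloxy)phenyl]prop-2-enoic acid | OC(=O)/C=C/c1ccc(O[Si](C)(C)C(C)(C)C)cc1 | intermediate
22 | [(2R,3S)-5-[3-(tert-butyldimethylsilyloxy)propyl]-7-methoxy-2-[3-methoxy-4-(triisopropylsilyloxy)phenyl]-2,3-dihydro-1-benzofuran-3-yl]methyl (E)-3-[4-(tert-butyldimethylsilyloxy)phenyl]prop-2-enoate | COc1cc([C@@H]2Oc3c(OC)cc(CCCO[Si](C)(C)C(C)(C)C)cc3[C@H]2COC(=O)/C=C/c2ccc(O[Si](C)(C)C(C)(C)C)cc2)ccc1O[Si](C(C)C)(C(C)C)C(C)C | intermediate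
23 | [(2R,3S)-2-(4-hydroxy-3-methoxyphenyl)-5-(3-hydroxypropyl)-7-methoxy-2,3-dihydro-1-benzofuran-3-yl]methyl (E)-3-(4-hydroxyphenyl)prop-2-enoate | COc1cc([C@@H]2Oc3c(OC)cc(CCCO)cc3[C@H]2COC(=O)/C=C/c2ccc(O)cc2)ccc1O | target

## Step count and risk

Total steps: 11. Longest linear sequence: 8 (steps 1, 2, 5, 6, 7, 8, 10, 11).

**Step 6 (key step).** Most likely failure: B-ring migration or elimination to the flavone competing with ring-bond migration; acid-induced ionisation at C2 eroding enantiopurity; or loss of the aryl silyl ether followed by oxidation of the freed phenol by iodine(III). Fallback, from 10 back to 14, replaces the iodane-induced shift by a carbene 1,2-shift. Detrifluoroacetylative diazo transfer (LiHMDS, CF3CO2CH2CF3, THF, −78 °C; then MsN3, Et3N) would give (2S)-6-bromo-3-diazo-8-methoxy-2-[3-methoxy-4-(triisopropylsilyloxy)phenyl]-2,3-dihydro-4H-chromen-4-one F1, with C2 spatially as in 10. Photochemical Wolff rearrangement in methanol contracts the ring through the ketene and should give 14 together with its C3 epimer, methyl (2R,3S)-5-bromo-7-methoxy-2-[3-methoxy-4-(triisopropylsilyloxy)phenyl]-2,3-dihydro-1-benzofuran-3-carboxylate F2. Catalytic DBU then equilibrates F2 to the trans ester 14.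

**Step 5.** Most likely failure: poor facial selectivity or slow insertion with the 8-methoxychromone; protodeboronation of the electron-rich boronic acid; or erosion of the silyl ether by fluoride released from hexafluorophosphate. Fallback, from 2 back to 10, replaces asymmetric C–C bond formation by a resolution. Vanillin is silylated to 3-methoxy-4-(triisopropylsilyloxy)benzaldehyde F3. Pyrrolidine-mediated condensation and oxa-Michael cyclisation of 2 with F3 gives racemic 6-bromo-8-methoxy-2-[3-methoxy-4-(triisopropylsilyloxy)phenyl]-2,3-dihydro-4H-chromen-4-one F4. Kinetic resolution by Ru(II)/TsDPEN asymmetric transfer hydrogenation (HCO2H/Et3N), with the catalyst enantiomer chosen to consume the (2S)-ketone, converts that enantiomer into (2S,4S)-6-bromo-8-methoxy-2-[3-methoxy-4-(triisopropylsilyloxy)phenyl]-3,4-dihydro-2H-chromen-4-ol F5. Unreduced (2R)-10 is separated by chromatography.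

**Step 8.** Most likely failure: slow transmetalation of the alkylborane with protodehalogenation of the electron-rich aryl bromide, or base-induced loss of the aryl silyl ether. Fallback, from 15 back to 18, uses an sp–sp2 coupling followed by saturation. Sonogashira coupling of 15 with tert-butyldimethyl(prop-2-yn-1-yloxy)silane (Pd(PPh3)2Cl2, CuI, Et3N, 70 °C) gives [(2R,3S)-5-[3-(tert-butyldimethylsilyloxy)prop-1-yn-1-yl]-7-methoxy-2-[3-methoxy-4-(triisopropylsilyloxy)phenyl]-2,3-dihydro-1-benzofuran-3-yl]methanol F6. Hydrogenation (H2, Pd/C, EtOAc, rt) then gives 18.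

**Step 11.** Most likely failure: incomplete cleavage of the hindered aryl triisopropylsilyl ether under buffered fluoride; with insufficient buffering, phenoxide-driven cleavage of the cinnamate or opening of the C2–O1 bond. Fallback, from 18 back to 23, frees the phenol before the ester is made and replaces steps 10 and 11. One equivalent of TBAF at −20 °C cleaves the aryl silyl ether selectively to give 4-[(2R,3S)-5-[3-(tert-butyldimethylsilyloxy)propyl]-3-(hydroxymethyl)-7-methoxy-2,3-dihydro-1-benzofuran-2-yl]-2-methoxyphenol F7. Mitsunobu esterification (PPh3, DIAD, THF, 0 °C) with unprotected 19 activates the primary alcohol, which the carboxylic acid captures in preference to either phenol. This gives [(2R,3S)-5-[3-(tert-butyldimethylsilyloxy)propyl]-2-(4-hydroxy-3-methoxyphenyl)-7-methoxy-2,3-dihydro-1-benzofuran-3-yl]methyl (E)-3-(4-hydroxyphenyl)prop-2-enoate F8. PPTS in methanol removes the remaining alkyl silyl ether to give 23.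

## Further compounds

F1 | step 6 | (2S)-6-bromo-3-diazo-8-methoxy-2-[3-methoxy-4-(triisopropylsilyloxy)phenyl]-2,3-dihydro-4H-chromen-4-one | COc1cc([C@@H]2Oc3c(OC)cc(Br)cc3C(=O)C2=[N+]=[N-])ccc1O[Si](C(C)C)(C(C)C)C(C)C
F2 | step 6 | methyl (2R,3S)-5-bromo-7-methoxy-2-[3-methoxy-4-(triisopropylsilyloxy)phenyl]-2,3-dihydro-1-benzofuran-3-carboxylate | COc1cc([C@@H]2Oc3c(OC)cc(Br)cc3[C@@H]2C(=O)OC)ccc1O[Si](C(C)C)(C(C)C)C(C)C
F3 | step 5 | 3-methoxy-4-(triisopropylsilyloxy)benzaldehyde | COc1cc(C=O)ccc1O[Si](C(C)C)(C(C)C)C(C)C
F4 | step 5 | racemic 6-bromo-8-methoxy-2-[3-methoxy-4-(triisopropylsilyloxy)phenyl]-2,3-dihydro-4H-chromen-4-one | COc1cc(C2Oc3c(OC)cc(Br)cc3C(=O)C2)ccc1O[Si](C(C)C)(C(C)C)C(C)C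
F5 | step 5 | (2S,4S)-6-bromo-8-methoxy-2-[3-methoxy-4-(triisopropylsilyloxy)phenyl]-3,4-dihydro-2H-chromen-4-ol | COc1cc([C@H]2Oc3c(OC)cc(Br)cc3[C@@H](O)C2)ccc1O[Si](C(C)C)(C(C)C)C(C)C
F6 | step 8 | [(2R,3S)-5-[3-(tert-butyldimethylsilyloxy)prop-1-yn-1-yl]-7-methoxy-2-[3-methoxy-4-(triisopropylsilyloxy)phenyl]-2,3-dihydro-1-benzofuran-3-yl]methanol | COc1cc([C@@H]2Oc3c(OC)cc(C#CCO[Si](C)(C)C(C)(C)C)cc3[C@H]2CO)ccc1O[Si](C(C)C)(C(C)C)C(C)C
F7 | step 11 | 4-[(2R,3S)-5-[3-(tert-butyldimethylsilyloxy)propyl]-3-(hydroxymethyl)-7-methoxy-2,3-dihydro-1-benzofuran-2-yl]-2-methoxyphenol | COc1cc([C@@H]2Oc3c(OC)cc(CCCO[Si](C)(C)C(C)(C)C)cc3[C@H]2CO)ccc1O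
F8 | step 11 | [(2R,3S)-5-[3-(tert-butyldimethylsilyloxy)propyl]-2-(4-hydroxy-3-methoxyphenyl)-7-methoxy-2,3-dihydro-1-benzofuran-3-yl]methyl (E)-3-(4-hydroxyphenyl)prop-2-enoate | COc1cc([C@@H]2Oc3c(OC)cc(CCCO[Si](C)(C)C(C)(C)C)cc3[C@H]2COC(=O)/C=C/c2ccc(O)cc2)ccc1O
A1 | alternative 1 | racemic trans methyl 2-(4-hydroxy-3-methoxyphenyl)-7-methoxy-5-[(E)-3-methoxy-3-oxoprop-1-enyl]-2,3-dihydro-1-benzofuran-3-carboxylate (one enantiomer drawn) | COc1cc([C@@H]2Oc3c(OC)cc(/C=C/C(=O)OC)cc3[C@H]2C(=O)OC)ccc1O
A2 | alternative 2 | methyl 2-[5-bromo-3-methoxy-2-[[3-methoxy-4-(triisopropylsilyloxy)phenyl]methoxy]phenyl]-2-diazoacetate | COC(=O)C(=[N+]=[N-])c1cc(Br)cc(OC)c1OCc1ccc(O[Si](C(C)C)(C(C)C)C(C)C)c(OC)c1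
A3 | alternative 3 | racemic methyl 2-(5-bromo-2-iodo-3-methoxyphenyl)-3-[3-methoxy-4-(triisopropylsilyloxy)phenyl]-3-oxopropanoate | COC(=O)C(c1cc(Br)cc(OC)c1I)C(=O)c1ccc(O[Si](C(C)C)(C(C)C)C(C)C)c(OC)c1
A4 | alternative 3 | methyl (2R,3R)-2-(5-bromo-2-iodo-3-methoxyphenyl)-3-hydroxy-3-[3-methoxy-4-(triisopropylsilyloxy)phenyl]propanoate | COc1cc([C@H](O)[C@@H](c2cc(Br)cc(OC)c2I)C(=O)OC)ccc1O[Si](C(C)C)(C(C)C)C(C)C
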